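**Plan**

- Retrosynthesis first cuts the C3–OH bond of ring C, leading back to the (2S)-flavanone 8. It then cuts the C6–CMe2 bond of ring A through a [3,3] shift, leading back to a 5-O-prenyl ether, and finally the O5–CH2 bond, leading back to homoeriodictyol and prenol.
- Enabling feature: C3 is a CH2 between C2, which carries ring B, and the C4 carbonyl, which is chelated to the 5-OH of ring A. Flavanone 3-hydroxylase grips exactly this unprotected array, so its iron-oxo unit reaches only the C3–H trans to the aryl group and leaves the phenols, both arenes and the vinyl group alone.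
- Forward: rings A, B and C are bought intact in homoeriodictyol and no ring is formed anywhere. The sequence is O7/O4' acetylation, Mitsunobu prenylation of O5, europium-catalysed Claisen shift to C6 and deacetylation, which gives racemic flavanone 7.
- Stereochemistry: C2 is fixed by chromatographic resolution of 7 (2S antipode 8). C3 is set by the enzyme, trans to the aryl group, giving (2R,3R). In-flask racemisation through the chalcone is not relied on, because re-closure through the other ortho oxygen could move the tert-allyl group to C8.

Key step: step 6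

Assumption: commercial homoeriodictyol is taken as the racemate (C2 is fixed only in step 5), and the dioxygenase is a recombinant flavanone 3-hydroxylase produced in Escherichia coli.

**Route**

Step 1
Reactants: 1 homoeriodictyol (racemic 5,7,4'-trihydroxy-3'-methoxyflavanone)
Product: 2 rac-7,4'-di-O-acetylhomoeriodictyol (5-OH free)
Conditions: Ac2O (2.1 equiv), pyridine, 0 °C to rt
Reagents that add atoms: acetic anhydride, CC(=O)OC(C)=O
Why: Selective O-acylation, in which the 7- and 4'-phenols are esterified while the 5-OH, held in a hydrogen bond to the C4 carbonyl, should stay free with a limited amount of anhydride at low temperature.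

Step 2
Reactants: 2 rac-7,4'-di-O-acetylhomoeriodictyol; 3 prenol (3-methylbut-2-en-1-ol)
Product: 4 rac-7,4'-di-O-acetyl-5-O-(3-methylbut-2-enyl)homoeriodictyol
Conditions: PPh3, diisopropyl azodicarboxylate (DIAD), THF, 0 °C to rt
Reagents that add atoms: none
Why: Mitsunobu etherification, in which the chelated 5-phenol is acidic enough to protonate the PPh3/DIAD betaine and displaces the oxyphosphonium of the primary allylic alcohol at CH2 without allylic transposition, under neutral conditions that spare the aryl acetates and ring C.

Step 3
Reactants: 4 rac-7,4'-di-O-acetyl-5-O-(3-methylbut-2-enyl)homoeriodictyol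
Product: 6 rac-7,4'-di-O-acetyl-6-(1,1-dimethylallyl)homoeriodictyol, via ortho-dienone 5 (not isolated)
Conditions: Eu(fod)3 (10 mol %; fod = 6,6,7,7,8,8,8-heptafluoro-2,2-dimethyl-3,5-octanedionate), CHCl3, 35 °C, stopped when 4 is consumed
Reagents that add atoms: none
Why: Aromatic Claisen rearrangement catalysed by the oxophilic trivalent europium centre bound at the C4 carbonyl/O5 pair; the [3,3] shift can reach only C6 because the other ortho carbon C4a is quaternary, it delivers the inverted 1,1-dimethylallyl group, and at mild temperature enolisation of dienone 5 to the 5-phenol should outrun the Cope shift toward C8.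

Step 4
Reactants: 6 rac-7,4'-di-O-acetyl-6-(1,1-dimethylallyl)homoeriodictyol
Product: 7 rac-6-(1,1-dimethylallyl)homoeriodictyol
Conditions: K2CO3 (0.3 equiv), MeOH, 0 °C, argon; then aq. NH4Cl
Reagents that add atoms: none
Why: Zemplén-type transesterification of two aryl acetates, fast at 0 °C because phenoxides are good leaving groups, so that exposure to base should be too short for retro-oxa-Michael opening of ring C, while the vinyl group is inert.

Step 5
Reactants: 7 rac-6-(1,1-dimethylallyl)homoeriodictyol
Product: 8 (2S)-6-(1,1-dimethylallyl)homoeriodictyol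
Conditions: preparative HPLC on silica-supported amylose tris(3,5-dimethylphenylcarbamate), n-hexane/2-propanol/0.1% HCO2H, rt
Reagents that add atoms: none
Why: Chromatographic resolution of a racemate with no bond change; flavanone antipodes are routinely separated on polysaccharide carbamate phases, the acidic eluent suppresses ring opening, and the 2S antipode is to be assigned by circular dichroism against (2S)-naringenin, which fixes C2.

Step 6
Reactants: 8 (2S)-6-(1,1-dimethylallyl)homoeriodictyol
Product: 9 (2R,3R)-6-(1,1-dimethylallyl)-3'-O-methyltaxifolin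
Conditions: recombinant flavanone 3-hydroxylase (its identity fixed by a screen for the 2R,3R product), FeSO4 (0.1 mM), disodium 2-oxoglutarate (3 equiv), sodium ascorbate, catalase, air, KH2PO4/K2HPO4 buffer pH 6.8, 5% DMSO, 30 °C; EtOAc extraction at pH 5
Reagents that add atoms: dioxygen, O=O
Why: The enzyme-bound divalent iron coordinates 2-oxoglutarate and O2, oxidative decarboxylation leaves succinate, CO2 and a tetravalent iron-oxo unit, this abstracts the C3 hydrogen lying trans to the C2 aryl group, and the hydroxyl rebounds onto the C3 radical from the same face, so only the C3–O bond forms and no ring is closed. The closest known reaction is the conversion of (2S)-naringenin and (2S)-eriodictyol into their (2R,3R)-dihydroflavonols by this kind of 2-oxoglutarate-dependent dioxygenase, a C–H hydroxylation with retention. The new C3 stereocentre is controlled by the active site, which holds ring B and the chelated C4 carbonyl/5-OH pair so that one C3–H faces the iron, together with the fixed 2S configuration of 8, giving the 2,3-trans (2R,3R) product. The step needs site selectivity for C3 and chemoselectivity over three free phenols, two electron-rich arenes, the benzylic C2–H and the vinyl group; all of this rests on recognition of the unprotected 5-hydroxychromanone and ring B, which 8 presents unchanged, whereas tolerance of the C6 tert-allyl group still has to be established. Near-neutral pH and a short reaction time should protect the product from C2/C3 epimerisation and from further oxidation to the flavonol. Any residual 2R antipode is not a substrate and is left behind.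

**Compound list**

1 | homoeriodictyol (racemic) | COc1cc(C2CC(=O)c3c(O)cc(O)cc3O2)ccc1O | starting material
2 | rac-7,4'-di-O-acetylhomoeriodictyol | COc1cc(C2CC(=O)c3c(O)cc(OC(C)=O)cc3O2)ccc1OC(C)=O | intermediate
3 | prenol (3-methylbut-2-en-1-ol) | CC(C)=CCO | starting material
4 | rac-7,4'-di-O-acetyl-5-O-(3-methylbut-2-enyl)homoeriodictyol | COc1cc(C2CC(=O)c3c(OCC=C(C)C)cc(OC(C)=O)cc3O2)ccc1OC(C)=O | intermediate
5 | ortho-dienone (C5 keto form with sp3 C6 carrying the 1,1-dimethylallyl group; not isolated) | C=CC(C)(C)C1C(OC(C)=O)=CC2=C(C1=O)C(=O)CC(c1ccc(OC(C)=O)c(OC)c1)O2 | intermediate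
6 | rac-7,4'-di-O-acetyl-6-(1,1-dimethylallyl)homoeriodictyol | C=CC(C)(C)c1c(OC(C)=O)cc2c(c1O)C(=O)CC(c1ccc(OC(C)=O)c(OC)c1)O2 | intermediate
7 | rac-6-(1,1-dimethylallyl)homoeriodictyol | C=CC(C)(C)c1c(O)cc2c(c1O)C(=O)CC(c1ccc(O)c(OC)c1)O2 | intermediate
8 | (2S)-6-(1,1-dimethylallyl)homoeriodictyol | C=CC(C)(C)c1c(O)cc2c(c1O)C(=O)C[C@@H](c1ccc(O)c(OC)c1)O2 | intermediate
9 | (2R,3R)-6-(1,1-dimethylallyl)-3'-O-methyltaxifolin | C=CC(C)(C)c1c(O)cc2c(c1O)C(=O)[C@H](O)[C@@H](c1ccc(O)c(OC)c1)O2 | target

**Step count and risks**

Total steps: 6. Longest linear sequence: 6 (from homoeriodictyol).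

Steps most likely to fail:

1. Step 6. The C6 tert-allyl group may prevent productive binding, so that turnover is absent or slow, or the enzyme may go on to desaturate the product to the flavonol. The fallback sets out from 8 and comes back at 9 by chemical enol oxidation. TMSOTf/Et3N in CH2Cl2 at 0 °C should silylate the three phenols and soft-enolise the ketone to (2S)-4,5,7,4'-tetrakis(trimethylsilyloxy)-6-(1,1-dimethylallyl)-3'-methoxyflav-3-ene F1. One equivalent of dimethyldioxirane in acetone at −78 to −40 °C should oxidise the electron-rich enol ether much faster than the vinyl group, from the face opposite the C2 aryl group (Rubottom oxidation), to give (2R,3R)-3,5,7,4'-tetrakis(trimethylsilyloxy)-6-(1,1-dimethylallyl)-3'-methoxyflavanone F2. Citric acid in MeOH at 0 °C removes the silyl groups and gives 9.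

2. Step 3. The allyl unit may migrate further from dienone 5 to C8 by a Cope shift, or the first-formed phenol may re-enter the dienone manifold under Lewis acid. The fallback sets out from 4 and comes back at 7 by intercepting the ortho product instead of relying on a kinetic stop. Heating 4 in N,N-diethylaniline with Ac2O and NaOAc at about 180 °C should rearrange it through dienone 5 and cap the new 5-phenol at once, giving rac-5,7,4'-tri-O-acetyl-6-(1,1-dimethylallyl)homoeriodictyol F3. F3 can no longer tautomerise back, and methanolysis of its three acetates under the conditions of step 4 gives 7.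

3. Step 4. Base may trigger retro-oxa-Michael opening of ring C, and re-closure through the other ortho oxygen would move the tert-allyl group to C8 (Wessely–Moser-type drift). The fallback sets out from 1 and comes back at 7 with acid-labile instead of base-labile protection. MOMCl/iPr2NEt in CH2Cl2 at 0 °C should give rac-7,4'-bis-O-(methoxymethyl)homoeriodictyol F4. Mitsunobu reaction with 3 (PPh3, DIAD, THF) gives rac-7,4'-bis-O-(methoxymethyl)-5-O-(3-methylbut-2-enyl)homoeriodictyol F5. Eu(fod)3 in CHCl3 rearranges it through the bis(methoxymethyl) ortho-dienone F6 (not isolated) to rac-7,4'-bis-O-(methoxymethyl)-6-(1,1-dimethylallyl)homoeriodictyol F7. HCl in MeOH at 40 °C, which the monosubstituted vinyl group should tolerate, releases 7.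

Further compounds
F1 | step 6 | (2S)-4,5,7,4'-tetrakis(trimethylsilyloxy)-6-(1,1-dimethylallyl)-3'-methoxyflav-3-ene | C=CC(C)(C)c1c(O[Si](C)(C)C)cc2c(c1O[Si](C)(C)C)C(O[Si](C)(C)C)=C[C@@H](c1ccc(O[Si](C)(C)C)c(OC)c1)O2
F2 | step 6 | (2R,3R)-3,5,7,4'-tetrakis(trimethylsilyloxy)-6-(1,1-dimethylallyl)-3'-methoxyflavanone | C=CC(C)(C)c1c(O[Si](C)(C)C)cc2c(c1O[Si](C)(C)C)C(=O)[C@H](O[Si](C)(C)C)[C@@H](c1ccc(O[Si](C)(C)C)c(OC)c1)O2
F3 | step 3 | rac-5,7,4'-tri-O-acetyl-6-(1,1-dimethylallyl)homoeriodictyol | C=CC(C)(C)c1c(OC(C)=O)cc2c(c1OC(C)=O)C(=O)CC(c1ccc(OC(C)=O)c(OC)c1)O2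
F4 | step 4 | rac-7,4'-bis-O-(methoxymethyl)homoeriodictyol | COc1cc(C2CC(=O)c3c(O)cc(OCOC)cc3O2)ccc1OCOC
F5 | step 4 | rac-7,4'-bis-O-(methoxymethyl)-5-O-(3-methylbut-2-enyl)homoeriodictyol | COc1cc(C2CC(=O)c3c(OCC=C(C)C)cc(OCOC)cc3O2)ccc1OCOC
F6 | step 4 | bis(methoxymethyl) ortho-dienone (C5 keto form, sp3 C6 carrying the 1,1-dimethylallyl group; not isolated) | C=CC(C)(C)C1C(OCOC)=CC2=C(C1=O)C(=O)CC(c1ccc(OCOC)c(OC)c1)O2
F7 | step 4 | rac-7,4'-bis-O-(methoxymethyl)-6-(1,1-dimethylallyl)homoeriodictyol | C=CC(C)(C)c1c(OCOC)cc2c(c1O)C(=O)CC(c1ccc(OCOC)c(OC)c1)O2
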